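All runs were computed from invented constants.

5 questions stand here, and behind them lies one decision: which of 4 recipes I charge next if I want double product to hold its share against tris adduct.

| flask | starting material | reagent | capture agent | temperature | remark | time |
|---|---|---|---|---|---|---|
| Wednesday's | 0.074 M | 0.185 M | 0.074 M | −10 °C | run made earlier |  |
| Sunday's | 0.050 M | 0.185 M | 0.074 M | 5 °C | run made earlier |  |
| Thursday's | 0.11 M | 0.185 M | 0.074 M | −10 °C | run made earlier |  |
| Saturday's | 0.074 M | 0.28 M | 0.074 M | 5 °C | run made earlier |  |
| alder | 0.074 M (fed, over 15 min) | 0.185 M | 0.0740 M | 5 °C | all else is in the flask from the start; the feed brings no volume worth counting | 20 min |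
| larch | 0.074 M | 0.185 M | 0.0740 M |  | everything together at the start at −15 °C, warmed to 5 °C at 15 min | 20 min |
| birch | 0.074 M | 0.185 M (fed, over 15 min) | 0.0740 M | 5 °C | all else is in the flask from the start; the feed brings no volume worth counting | 20 min |
| elm | 0.074 M | 0.185 M (fed, over 15 min) | 0.0740 M |  | the addition at −15 °C, then warmed to 5 °C; the feed brings no volume worth counting | 20 min |

- Wednesday's (time / min: double product / %, tris adduct / %): 2.00: 0.7, 0; 4.00: 2.3, 0.6; 6.00: 2.8, 1.9; 12.0: 2.1, 5.1; 25.0: 1.6, 9.1
- Sunday's (time / min: double product / %, tris adduct / %): 1.00: 3.5, 1.6; 3.00: 1.9, 6.2; 6.00: 2.1, 9.4; 8.00: 0, 10.0; 12.0: 0, 8.5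
- Thursday's (time / min: double product / %, tris adduct / %): 2.00: 1.1, 0.4; 4.00: 1.5, 0.4; 6.00: 1.9, 1.5; 12.0: 1.9, 2.7; 25.0: 0.6, 5.6
- Saturday's (time / min: double product / %, tris adduct / %): 2.50: 2.7, 8.6; 5.00: 1.2, 11.7; 8.00: 1.4, 13.3; 10.0: 0.3, 11.7; 12.0: 0, 11.1

(standard deviation of a reading: 0.5 percentage points)

* the flask with the highest share of double product in double product plus tris adduct ("all alike" if they lie within 1.5 percentage points) (alder / larch / birch / elm / all alike)
* share of double product in double product plus tris adduct at the end, alder
* share of double product in double product plus tris adduct at the end, larch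
* share of double product in double product plus tris adduct at the end, birch
* share of double product in double product plus tris adduct at the end, elm

- the analysis behind the earlier runs scatters by 0.5 percentage points, standard deviation

In the runs tris adduct grows behind double product, so I count the turnovers the material has had. Dividing the rise of tris adduct by the double product standing during that rise, I read a pseudo-first-order constant of 0.852 min⁻¹ in Sunday's run and 0.218 min⁻¹ in Wednesday's. Both are readings and carry their scatter, and the two runs charge the same 0.185 M of reagent but differ in starting material, 0.050 M against 0.074 M. A minute at −10 °C therefore counts for less than one at 5 °C, by a factor of 3.91. I stretch this by my own extrapolation to 6.17 for −15 °C.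

Elm's reagent, fed cold, has on average half the feed time behind it before the warming, so elm stands at 6.22 min. That figure is the warm age: the average minutes a charge has spent in the flask, with each cold minute divided by the factor. Larch stands at 7.43 min, which is older than elm, and alder and birch both stand at 12.5 min, older again.

The warm runs read a share of 18.3% at 6.00 min on Sunday and 9.30% at 5.00 min on Saturday, while at 12.0 min both read 0% of double product. So I would charge elm, then larch; warm age does not part alder from birch.

The forecast also names elm, with 10% there, 6% for larch, 4% for birch and 2.5% for alder, so unlike my count it parts those last two. Its ground: “Elm holds the most, with the least reagent”.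

The flasks give 10.5% for elm, 7.26% for larch, 2.75% for alder and 1.33% for birch.

    starting material + reagent → first product + by-product (k = 0.320 M⁻¹ s⁻¹, Ea = 61.0 kJ mol⁻¹)
    reagent + first product → double product + by-product (k = 0.00660 M⁻¹ s⁻¹, Ea = 59.0 kJ mol⁻¹)
    reagent + double product → tris adduct + by-product (k = 0.140 M⁻¹ s⁻¹, Ea = 63.0 kJ mol⁻¹)
    reagent + tris adduct ⇌ tetra adduct + by-product (K = 1.80, k = 0.00530 M⁻¹ s⁻¹, Ea = 53.0 kJ mol⁻¹, ΔH = −47.0 kJ mol⁻¹)
    first product → side product (k = 0.00490 s⁻¹, Ea = 74.0 kJ mol⁻¹)
    first product + capture agent → trapped intermediate (k = 0.0170 M⁻¹ s⁻¹, Ea = 65.0 kJ mol⁻¹)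
    (constants at 5 °C)

Elm ends with 11.0% of first product beside 0.905% of double product, and alder with 2.84% beside 0.245%. The ratios are 0.0823 and 0.0863, so in these two flasks double product stands in step with first product, and elm, at a warm age of 6.22 min against 12.5 min, holds more first product than alder. The neighbour flask, elm's recipe with 0.18 M of starting material, has the same warm age by this count, yet with reagent down to 4.03% of its charge its share stands at 55.3%.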